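The route rests on reading the cyclopentene ring (C9, C10, C17, C16, C15; Daphniphyllum numbering) as a cyclopent-2-en-1-ol. Carbinol C9 is the atom where the cyclopentene, the cyclopentane and the seven-membered carbocycle meet. Together with C15 and C16 it is a 2-methylenecyclopentanone, and C10=C17 is a terminal alkyne. One cobalt-catalysed reductive [3+2] union makes C16–C17, then C9–C10 across the ten-membered ring so formed. This closes the cyclopentene and the seven-membered carbocycle together and sets the tertiary alcohol and C15. The precursor is a spiro piperidine–cyclopentanone locked by the seven-membered lactone, so that an axial butynyl arm lies next to the enone. It is built in eleven steps from methyl (R)-3-oxocyclopentanecarboxylate.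

Key step: step 12

Remark on the chemistry:
- Atom labels by ring:
  - piperidine N–C1–C8–C5–C6–C7
  - lactone C5–C21–O–C22–C14–C13–C8
  - cyclopentane C8–C9–C15–C14–C13
  - cyclopentene C9–C10=C17–C16–C15
  - seven-membered carbocycle C5–C6–C12–C11–C10–C9–C8
  - side chain C4–C3–C2(=O)–C18(C19)(C20)
- With these labels the target is 5R,6S,8R,9R,14R,15R.
- The C15 epimers of 11–21 are assumed to be carried together, because C15 becomes trigonal in 22.

Step 1
Reactants: 1 vinyltriphenylphosphonium bromide; 2 methylamine
Product: 3 [2-(methylamino)ethyl]triphenylphosphonium bromide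
Conditions: MeNH2 (10 equiv, 2 M in THF), MeCN, 0 °C to rt
Reagents that add atoms: none
Why: Aza-Michael addition of an amine to a vinylphosphonium salt is fast, and the large excess of methylamine should stop it at the secondary amine.

Step 2
Reactants: 4 methyl (1R)-3-oxocyclopentane-1-carboxylate; 5 methyl dimethoxyacetate
Product: 6 methyl (1R)-4-(dimethoxyacetyl)-3-oxocyclopentane-1-carboxylate (enolised 1,3-diketone)
Conditions: LiHMDS (2.2 equiv), THF, −78 °C; 5; to −30 °C; AcOH
Reagents that add atoms: none
Why: Crossed Claisen acylation in which the kinetic lithium enolate forms at C8, away from the ester-bearing C14, the non-enolisable α,α-dialkoxy ester is a good acyl donor, the second equivalent of base stores 6 as its enolate, and the low temperature should leave the C14 centre untouched.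

Step 3
Reactants: 6 diketone; 3 aminoethylphosphonium salt; 7 formaldehyde (as paraformaldehyde)
Product: 8 Mannich salt, methyl (1R)-4-(dimethoxyacetyl)-4-({methyl[2-(triphenylphosphonio)ethyl]amino}methyl)-3-oxocyclopentane-1-carboxylate bromide, C1 trans to the ester
Conditions: (CH2O)n, MeCN, 4 Å MS, rt
Reagents that add atoms: none
Why: Mannich reaction of an acidic 1,3-diketone with the iminium ion from 3 and formaldehyde, in which the planar C8 enol should be attacked on the ring face opposite the C14 ester, setting the quaternary centre C8 with C1 trans and C5 cis to C22 (the minor epimer is removed at 12).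

Step 4
Reactants: 8 Mannich salt; 9 chloromethyl phenyl sulfide
Product: 11 spiro acetal, methyl 10-(dimethoxymethyl)-7-methyl-1-oxo-2-[(phenylsulfanyl)methyl]-7-azaspiro[4.5]dec-9-ene-3-carboxylate, via potassium enolate 10 (not isolated)
Conditions: KHMDS (2.3 equiv), THF, −78 to 0 °C; then 9, NaI (10 mol %), −78 °C to rt
Reagents that add atoms: potassium hexamethyldisilazide, C[Si](C)(C)[N-][Si](C)(C)C.[K+] (its potassium is found in 10 only)
Why: Intramolecular Wittig olefination of a (2-aminoethyl)phosphonium ylide followed by enolate alkylation, in which the second equivalent of base hides the enolisable C9 ketone as enolate 10 so that the ylide carbon C6 should meet only the activated, non-enolisable C5 ketone (six-membered ring), and 10 is then alkylated at C15, its only α-position, to carry C16 as a masked methylene.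

Step 5
Reactants: 11 spiro acetal
Product: 12 spiro enal, methyl 10-formyl-7-methyl-1-oxo-2-[(phenylsulfanyl)methyl]-7-azaspiro[4.5]dec-9-ene-3-carboxylate
Conditions: 1 M HCl, THF, 0 °C; NaHCO3
Reagents that add atoms: water, O
Why: Acid hydrolysis of an allylic acetal is very fast, so ester, sulfide and ketone should survive while the amine is merely protonated.

Step 6
Reactants: 12 spiro enal; 13 (4-bromobut-1-yn-1-yl)trimethylsilane
Product: 15 silyl enol ether, C12 arm on C6 cis to C9, via Grignard reagent 14 (not isolated)
Conditions: 13, Mg, THF, rt; then CuBr·SMe2 (10 mol %), DMPU, TMSCl, 12, THF, −78 °C; cold pH 7 buffer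
Reagents that add atoms: chlorotrimethylsilane, C[Si](C)(C)Cl; magnesium, [Mg] (found in 14 only)
Why: Copper-catalysed, chlorosilane-accelerated conjugate addition of a Grignard reagent to an enal, in which axial attack at C6 runs alongside the pseudoaxial substituent of C8 and should choose the half-chair that puts the flat ketone carbon C9 rather than C13H2 there, placing C12 cis to C9 and giving the C5 enolate regiospecifically as its silyl ether.

Step 7
Reactants: 15 silyl enol ether; 16 4-methylpent-1-en-3-one
Product: 17 keto aldehyde, C5 quaternary with C4 trans to the C12 arm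
Conditions: BF3·OEt2 (2.5 equiv), iPrOH (1 equiv), CH2Cl2/MeNO2, −78 °C; NaHCO3 aq
Reagents that add atoms: none
Why: Mukaiyama–Michael addition of an aldehyde silyl enol ether to an unhindered vinyl ketone with an alcohol as proton source, in which allylic 1,3-strain with the exocyclic enol ether keeps the C6 arm axial so that C4 should bond to C5 on the opposite face, setting the second quaternary centre.

Step 8
Reactants: 17 keto aldehyde
Product: 18 hydroxy ketone (C21H2OH)
Conditions: NaBH4, MeOH/CH2Cl2, −78 to −40 °C
Reagents that add atoms: none
Why: Chemoselective borohydride reduction, since at low temperature the aldehyde should react well before the two α-branched ketones and the ester.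

Step 9
Reactants: 18 hydroxy ketone
Product: 19 silylated keto lactone (lactone C5–C21–O–C22–C14–C13–C8 closed)
Conditions: Ti(OiPr)4 (20 mol %), toluene, 5 Å MS, 110 °C
Reagents that add atoms: none
Why: Titanate-catalysed transesterification with removal of methanol, possible because C21–OH and the C22 ester lie on the same face of the cyclopentanone, whereas a C8 or C14 epimer cannot close the bridged seven-membered lactone.

Step 10
Reactants: 19 silylated keto lactone
Product: 20 alkynyl keto lactone
Conditions: TBAF, AcOH (1:1), THF, 0 °C
Reagents that add atoms: none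
Why: Buffered fluoride protodesilylation frees the alkyne without the base that would expel thiophenolate or open the lactone.

Step 11
Reactants: 20 alkynyl keto lactone
Product: 22 enone alkyne (2-methylenecyclopentanone with axial but-3-ynyl arm), via sulfoxide 21 (not isolated)
Conditions: NaIO4, MeOH/H2O, 0 °C; then toluene, 60 °C
Reagents that add atoms: sodium periodate, [Na+].[O-]I(=O)(=O)=O (its oxygen is found in 21 only)
Why: Sulfide oxidation and sulfoxide syn-elimination, in which periodate leaves the amine alone, the only β-hydrogen is the acidic C15–H, and the double bond cannot move into the ring because C14 is a bridgehead of the lactone bicycle.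

Step 12
Reactants: 22 enone alkyne
Product: 23 target CNP0242289.1
Conditions: CoI2 (10 mol %), dppe (12 mol %), Zn (3 equiv), ZnI2 (20 mol %), H2O (3 equiv), MeCN, 50 °C, syringe-pump addition of 22, 2 mM
Reagents that add atoms: none
Why: Proposed new method: monovalent cobalt (from CoI2, dppe and Zn) should bind the alkyne and the C15=C16 methylene of 22 and couple their unsubstituted termini (C17–C16) to a cobaltacycle whose carbon chain is a ten-membered ring, water then protonates the enolate carbon C15, the alkenyl–cobalt carbon C10 adds across the ring to the C9 ketone, and Zn returns the catalyst. The closest known reaction type is the cobalt-catalysed reductive [3+2] cycloaddition of alkynes with cyclic enones to bicyclic tertiary cyclopentenols (nickel does the same with enals); not yet shown are an exocyclic enone and a tether that runs from the alkyne to the α′-carbon C8. The C10-to-C9 attack closes the cyclopentene as a 5-exo-trig and the seven-membered carbocycle as a 7-exo-trig addition to one carbonyl carbon. C9 is controlled by the tether, which hangs from C6 on the C5 side of the cyclopentanone and lets C10 reach only that face (OH syn to C1), and C15 by the new C16–C17 bond, which holds C16 on the same face so that the proton comes from the open face and the bicyclo[3.3.0]octene is cis-fused. The step needs regioselectivity (substituted alkyne carbon to the carbonyl), chemoselectivity (C9 before the C2 ketone) and ring closure before oligomerisation. These are secured by the usual placing of the metal at the substituted alkyne carbon, by the distance of C2, and by the lactone, which locks the piperidine chair with the C6 arm and C9 1,3-diaxial, helped by slow addition at high dilution.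

Compound list
1 | vinyltriphenylphosphonium bromide | C=C[P+](c1ccccc1)(c1ccccc1)c1ccccc1.[Br-] | starting material
2 | methylamine | CN | starting material
3 | [2-(methylamino)ethyl]triphenylphosphonium bromide | CNCC[P+](c1ccccc1)(c1ccccc1)c1ccccc1.[Br-] | intermediate
4 | methyl (1R)-3-oxocyclopentane-1-carboxylate | COC(=O)[C@@H]1CCC(=O)C1 | starting material
5 | methyl dimethoxyacetate | COC(=O)C(OC)OC | starting material
6 | methyl (1R)-4-(dimethoxyacetyl)-3-oxocyclopentane-1-carboxylate (C8 enolised) | COC(=O)[C@@H]1CC(C(=O)C(OC)OC)C(=O)C1 | intermediate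
7 | formaldehyde (as paraformaldehyde) | C=O | starting material
8 | Mannich salt, C1 trans to the C14 ester | COC(=O)[C@@H]1C[C@](CN(C)CC[P+](c2ccccc2)(c2ccccc2)c2ccccc2)(C(=O)C(OC)OC)C(=O)C1.[Br-] | intermediate
9 | chloromethyl phenyl sulfide | ClCSc1ccccc1 | starting material
10 | potassium C9/C15 enolate of the spiro acetal | COC(=O)[C@@H]1C[C@@]2(CN(C)CC=C2C(OC)OC)C([O-])=C1.[K+] | intermediate
11 | spiro acetal, methyl 10-(dimethoxymethyl)-7-methyl-1-oxo-2-[(phenylsulfanyl)methyl]-7-azaspiro[4.5]dec-9-ene-3-carboxylate (both C15 epimers) | COC(=O)[C@@H]1C[C@@]2(CN(C)CC=C2C(OC)OC)C(=O)C1CSc1ccccc1 | intermediate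
12 | spiro enal, 10-formyl analogue of 11 | COC(=O)[C@@H]1C[C@@]2(CN(C)CC=C2C=O)C(=O)C1CSc1ccccc1 | intermediate
13 | (4-bromobut-1-yn-1-yl)trimethylsilane | C[Si](C)(C)C#CCCBr | starting material
14 | [4-(trimethylsilyl)but-3-yn-1-yl]magnesium bromide | C[Si](C)(C)C#CCC[Mg]Br | intermediate
15 | silyl enol ether, silylbutynyl arm on C6 cis to C9 | COC(=O)[C@@H]1C[C@@]2(CN(C)C[C@@H](CCC#C[Si](C)(C)C)C2=CO[Si](C)(C)C)C(=O)C1CSc1ccccc1 | intermediate
16 | 4-methylpent-1-en-3-one | C=CC(=O)C(C)C | starting material
17 | keto aldehyde, C5 bearing CHO and the 4-methyl-3-oxopentyl chain (chain trans to the C6 arm) | COC(=O)[C@@H]1C[C@@]2(CN(C)C[C@@H](CCC#C[Si](C)(C)C)[C@]2(C=O)CCC(=O)C(C)C)C(=O)C1CSc1ccccc1 | intermediate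
18 | hydroxy ketone, CH2OH in place of CHO | COC(=O)[C@@H]1C[C@@]2(CN(C)C[C@@H](CCC#C[Si](C)(C)C)[C@]2(CO)CCC(=O)C(C)C)C(=O)C1CSc1ccccc1 | intermediate
19 | silylated keto lactone (piperidine, cyclopentanone and seven-membered lactone) | CC(C)C(=O)CC[C@]12COC(=O)[C@@H]3C[C@@]1(CN(C)C[C@H]2CCC#C[Si](C)(C)C)C(=O)C3CSc1ccccc1 | intermediate
20 | alkynyl keto lactone | CC(C)C(=O)CC[C@]12COC(=O)[C@@H]3C[C@@]1(CN(C)C[C@H]2CCC#C)C(=O)C3CSc1ccccc1 | intermediate
21 | sulfoxide of 20 | CC(C)C(=O)CC[C@]12COC(=O)[C@@H]3C[C@@]1(CN(C)C[C@H]2CCC#C)C(=O)C3CS(=O)c1ccccc1 | intermediate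
22 | enone alkyne, C15=C16H2 next to the C9 ketone, but-3-ynyl arm on C6 | CC(C)C(=O)CC[C@]12COC(=O)[C@@H]3C[C@@]1(CN(C)C[C@H]2CCC#C)C(=O)C3=C | intermediate
23 | CNP0242289.1 (5R,6S,8R,9R,14R,15R in the labels used here) | CC(C)C(=O)CC[C@]12COC(=O)[C@@H]3C[C@]14CN(C)C[C@H]2CCC1=CC[C@H]3[C@@]14O | target

Total step count: 12. Longest linear sequence: 11 steps (steps 2 to 12 from 4; the branch through step 1 is equally long).

Steps most likely to fail

Step 12.
- What may go wrong: the alkenyl–cobalt bond may be protonated before it adds across the ring, the alkyne may oligomerise, or the exocyclic enone may be reduced or dimerise.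
- The fallback sets out from 22, comes back at 23 and uses known chemistry only.
- Lithium divinylcuprate, (CH2=CH)2CuLi, adds to C16, and the enolate is protonated from the open face to give the allyl ketone F1.
- B-iodo-9-borabicyclo[3.3.1]nonane followed by acetic acid turns the alkyne into the 2-iodoalkene F2.
- A Nozaki–Hiyama–Kishi reaction (CrCl2, NiCl2 2 mol %, DMSO) closes the seven-membered carbocycle onto C9 to give the dienol F3.
- Ring-closing metathesis of the camphorsulfonate salt of F3 with the second-generation Hoveyda–Grubbs catalyst then closes the cyclopentene, still as the last ring.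

Step 7.
- What may go wrong: bond formation next to the quaternary C8 may be so slow that loss of the silyl group or polymerisation of the vinyl ketone wins.
- The fallback sets out from 15, comes back at 17 and replaces Lewis-acid activation by a Stork enamine reaction.
- 15 is hydrolysed (citric acid, THF/H2O) to the aldehyde F4.
- F4 is condensed with pyrrolidine (benzene, 4 Å MS) to the enamine F5.
- F5 is heated with 16 in dioxane to the aminodihydropyran F6, which is opened with aqueous acetic acid/sodium acetate.

Step 6.
- What may go wrong: poor or inverted facial selectivity of the conjugate addition at C6.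
- The fallback sets out from 12, comes back at 15 and reverses the order in which carbon and hydrogen arrive.
- The wrongly configured silyl enol ether F7 is oxidised (Saegusa–Ito oxidation, Pd(OAc)2, MeCN) to the tetrasubstituted enal F8, which erases C6.
- Conjugate reduction with [(Ph3P)CuH]6 and TMSCl then delivers hydride along the same preferred trajectory, which now leaves the arm on the face of C9.

Further compounds
F1 | step 12 | allyl ketone (C16H2–CH=CH2 on C15, cis to C22) | CC(C)C(=O)CC[C@]12COC(=O)[C@@H]3C[C@@]1(CN(C)C[C@H]2CCC#C)C(=O)[C@@H]3CC=C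
F2 | step 12 | 2-iodoalkene | CC(C)C(=O)CC[C@]12COC(=O)[C@@H]3C[C@@]1(CN(C)C[C@H]2CCC(I)=C)C(=O)[C@@H]3CC=C
F3 | step 12 | dienol (seven-membered carbocycle closed, C10 methylidene, C15 allyl) | CC(C)C(=O)CC[C@]12COC(=O)[C@@H]3C[C@]14CN(C)C[C@H]2CCC(=C)[C@]4(O)[C@@H]3CC=C
F4 | step 7 | aldehyde (C5–H) | COC(=O)[C@@H]1C[C@@]2(CN(C)C[C@@H](CCC#C[Si](C)(C)C)C2C=O)C(=O)C1CSc1ccccc1
F5 | step 7 | pyrrolidine enamine | COC(=O)[C@@H]1C[C@@]2(CN(C)C[C@@H](CCC#C[Si](C)(C)C)C2=CN2CCCC2)C(=O)C1CSc1ccccc1
F6 | step 7 | aminodihydropyran adduct | COC(=O)[C@@H]1C[C@@]2(CN(C)C[C@@H](CCC#C[Si](C)(C)C)[C@]23CC=C(C(C)C)OC3N3CCCC3)C(=O)C1CSc1ccccc1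
F7 | step 6 | C6 epimer of 15 | COC(=O)[C@@H]1C[C@@]2(CN(C)C[C@H](CCC#C[Si](C)(C)C)C2=CO[Si](C)(C)C)C(=O)C1CSc1ccccc1
F8 | step 6 | tetrasubstituted enal | COC(=O)[C@@H]1C[C@@]2(CN(C)CC(CCC#C[Si](C)(C)C)=C2C=O)C(=O)C1CSc1ccccc1
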